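**Plan**
1. Numbering: ring A is C1–C5 and C10; ring B is C5–C10; the bridged part is C8, C9 and C11–C16, with C12 between C11 and C13. C17 is the exocyclic CH2 and C20 the C10 methyl.
2. Enabling feature: ring B is a cyclohexene whose tetrasubstituted C8=C9 alkene is also the three-carbon bridge of the bicyclo[3.2.1]octane, and whose C10 is quaternary and C6 oxygenated. Cutting C7–C8 and C9–C10 therefore gives a C8≡C9 bicyclooctyne and a ring A diene C7=C6(OAc)–C5=C10.
3. Further cuts: the bicycle at C11–C15 (enol ether onto alkyne) and ring C at C11–C12 and C13–C14 (aldehyde plus enone annulation). The C15 carbonyl and C17 are installed last, by cleaving a C15 methylidene and then methylenating C16.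
4. Forward order: ring A diene (steps 1–6); ring C, then the bridged ring and the C8-silyl/C9-triflate (steps 7–17; the C9 ketone can enolise only towards C8); ring B by (4+2) cycloaddition (step 18); C5/C6, acetates, enone and desilylation (steps 19–23).
5. Stereochemistry: C1 by CBS reduction; C13 by organocatalytic Michael addition; C12 by hydride delivery anti to the C13 side chain; C11 by the bridging cyclisation; C10 by cycloaddition anti to the C1 acetate; C5 and C6 by protonation and hydride attack anti to the C10 methyl.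

Key step: step 18

Remark: pent-4-ynal is taken as a purchasable aldehyde. α/β refer to the usual drawing with the C10 methyl α.

**Step 1**
Reactants: 1 4,4-dimethylcyclohexane-1,3-dione
Product: 2 2,4,4-trimethylcyclohexane-1,3-dione
Conditions: MeI, K2CO3, acetone, reflux
Reagents that add atoms: iodomethane, CI
Why: C-alkylation of a cyclic β-diketone: the potassium enolate is methylated at the doubly activated central carbon.

**Step 2**
Reactants: 2 2,4,4-trimethylcyclohexane-1,3-dione
Product: 3 3-isobutoxy-2,6,6-trimethylcyclohex-2-en-1-one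
Conditions: i-BuOH, TsOH·H2O (cat.), toluene, reflux, Dean–Stark
Reagents that add atoms: 2-methylpropan-1-ol, CC(C)CO
Why: Reversible acid-catalysed enol etherification should place the alkoxy group on the carbonyl remote from the gem-dimethyl group, leaving the hindered carbonyl free for the next addition.

**Step 3**
Reactants: 3 3-isobutoxy-2,6,6-trimethylcyclohex-2-en-1-one
Product: 5 3-ethynyl-2,4,4-trimethylcyclohex-2-en-1-one, via propargylic alkoxide 4 (not isolated)
Conditions: HC≡CMgBr, THF, 0 to 23 °C; then 2 M HCl, 23 °C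
Reagents that add atoms: ethynylmagnesium bromide, C#C[Mg]Br
Why: Stork–Danheiser sequence: 1,2-addition of the acetylide to the vinylogous ester, then acid hydrolysis of the enol ether with loss of water, transposes the enone.

**Step 4**
Reactants: 5 3-ethynyl-2,4,4-trimethylcyclohex-2-en-1-one
Product: 6 (S)-3-ethynyl-2,4,4-trimethylcyclohex-2-en-1-ol
Conditions: (R)-2-methyl-CBS-oxazaborolidine (20 mol %), catecholborane, toluene, −78 °C
Reagents that add atoms: none
Why: Corey–Bakshi–Shibata reduction: the catalyst distinguishes the substituted alkenyl flank (large) from the CH2 flank (small) and should give the S carbinol (C1 of the target), while catecholborane at low temperature leaves the alkyne alone.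

**Step 5**
Reactants: 6 (S)-3-ethynyl-2,4,4-trimethylcyclohex-2-en-1-ol
Product: 7 (S)-3-ethynyl-2,4,4-trimethylcyclohex-2-en-1-yl acetate
Conditions: Ac2O, Et3N, DMAP (cat.), CH2Cl2, 23 °C
Reagents that add atoms: acetic anhydride, CC(=O)OC(C)=O
Why: DMAP-catalysed acylation of a secondary allylic alcohol installs the final C1 ester, which later shields one face of the diene.

**Step 6**
Reactants: 7 (S)-3-ethynyl-2,4,4-trimethylcyclohex-2-en-1-yl acetate
Product: 8 1-[(3S)-3-acetoxy-2,6,6-trimethylcyclohex-1-en-1-yl]vinyl acetate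
Conditions: AcOH, [RuCl2(p-cymene)]2 (2 mol %), P(2-furyl)3, Na2CO3 (cat.), toluene, 60 °C
Reagents that add atoms: acetic acid, CC(=O)O
Why: Ruthenium-catalysed Markovnikov hydro-acyloxylation of the terminal alkyne of a 1,3-enyne gives the 2-acetoxy-1,3-diene, which carries C6 at the ketone oxidation level.

**Step 7**
Reactants: 9 pent-4-ynal; 10 but-3-en-2-one
Product: 12 (R)-4-(prop-2-yn-1-yl)cyclohex-2-en-1-one, via keto aldehyde 11 (not isolated)
Conditions: (R)-α,α-diphenylprolinol trimethylsilyl ether (5 mol %), ethyl 3,4-dihydroxybenzoate (20 mol %), neat, 4 °C; then 0.1 M aq KOH, n-Bu4NOH (cat.), Et2O–THF, reflux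
Reagents that add atoms: none
Why: Enamine Michael addition, with the enone approaching anti to the bulky diarylmethyl group of the catalyst, should set C13 (R), and the base-mediated intramolecular aldol condensation (Robinson-type annulation) closes ring C.

**Step 8**
Reactants: 12 (R)-4-(prop-2-yn-1-yl)cyclohex-2-en-1-one
Product: 13 (4R)-2,3-epoxy-4-(prop-2-yn-1-yl)cyclohexan-1-one
Conditions: 30% H2O2, NaOH (cat.), MeOH, 0 °C
Reagents that add atoms: hydrogen peroxide, OO
Why: Weitz–Scheffer nucleophilic epoxidation of the enone occurs anti to the C13 substituent; the new stereocentres are erased in step 10.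

**Step 9**
Reactants: 13 (4R)-2,3-epoxy-4-(prop-2-yn-1-yl)cyclohexan-1-one
Product: 14 (3S,4R)-3-hydroxy-4-(prop-2-yn-1-yl)cyclohexan-1-one
Conditions: (PhSe)2, NaBH4, EtOH; AcOH, 0 to 23 °C
Reagents that add atoms: none
Why: Reductive opening of an α,β-epoxy ketone with sodium phenylselenoborate cleaves only the Cα–O bond and gives the β-hydroxy ketone without reducing the ketone or the alkyne.

**Step 10**
Reactants: 14 (3S,4R)-3-hydroxy-4-(prop-2-yn-1-yl)cyclohexan-1-one
Product: 15 (R)-4-(prop-2-yn-1-yl)cyclohexane-1,3-dione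
Conditions: IBX, EtOAc, 75 °C
Reagents that add atoms: none
Why: IBX oxidation of a β-hydroxy ketone gives the β-diketone without over-oxidation at the central carbon, and the neutral medium should not epimerise C13.

**Step 11**
Reactants: 15 (R)-4-(prop-2-yn-1-yl)cyclohexane-1,3-dione
Product: 16 (R)-3-methoxy-6-(prop-2-yn-1-yl)cyclohex-2-en-1-one
Conditions: HC(OMe)3, MeOH, TsOH·H2O (cat.), 23 °C
Reagents that add atoms: methanol, CO; trimethyl orthoformate, COC(OC)OC
Why: Reversible acid-catalysed enol etherification should favour the methoxy group on the carbonyl remote from the C13 substituent; the minor regioisomer would be removed by chromatography.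

**Step 12**
Reactants: 16 (R)-3-methoxy-6-(prop-2-yn-1-yl)cyclohex-2-en-1-one
Product: 17 (1S,6R)-3-methoxy-6-(prop-2-yn-1-yl)cyclohex-2-en-1-ol
Conditions: LiBH(s-Bu)3, THF, −78 to 0 °C; then H2O
Reagents that add atoms: none
Why: 1,2-Reduction by a bulky trialkylborohydride, which approaches anti to the adjacent substituent as in the cis-selective reduction of 2-alkylcyclohexanones, should set C12 with oxygen cis to the propargyl group.

**Step 13**
Reactants: 17 (1S,6R)-3-methoxy-6-(prop-2-yn-1-yl)cyclohex-2-en-1-ol
Product: 18 tert-butyl{[(1S,6R)-3-methoxy-6-(prop-2-yn-1-yl)cyclohex-2-en-1-yl]oxy}dimethylsilane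
Conditions: TBSCl, imidazole, DMF, 23 °C (crude 17 used at once)
Reagents that add atoms: tert-butyldimethylsilyl chloride, CC(C)(C)[Si](C)(C)Cl
Why: Silylation under basic conditions protects the acid-sensitive allylic alcohol as an ether that should survive fluoride, base and hydride later on.

**Step 14**
Reactants: 18 tert-butyl{[(1S,6R)-3-methoxy-6-(prop-2-yn-1-yl)cyclohex-2-en-1-yl]oxy}dimethylsilane
Product: 19 8-syn-(tert-butyldimethylsilyloxy)-7-methylidenebicyclo[3.2.1]octan-2-one
Conditions: Ph3PAuCl (5 mol %), AgBF4 (5 mol %), CH2Cl2–H2O (10:1), 23 °C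
Reagents that add atoms: water, O
Why: Gold-catalysed 5-exo-dig carbocyclisation of an enol ether onto a terminal alkyne (Conia-ene type): C11 attacks the activated alkyne held axially on C13, water hydrolyses the oxocarbenium ion to the C9 ketone, and the cis bridge fixes C11 and leaves the C12 silyloxy group syn to the new two-carbon bridge.

**Step 15**
Reactants: 19 8-syn-(tert-butyldimethylsilyloxy)-7-methylidenebicyclo[3.2.1]octan-2-one
Product: 21 3-diazo derivative of ketone 19, via trifluoroacetyl ketone 20 (not isolated)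
Conditions: LiN(SiMe3)2, THF, −78 °C; CF3CO2CH2CF3; then MsN3, Et3N, H2O, MeCN, 23 °C; aq NaOH wash
Reagents that add atoms: methanesulfonyl azide, CS(=O)(=O)N=[N+]=[N-]
Why: Deacylative (Regitz-type) diazo transfer: C11 is a bridgehead, so the ketone can enolise only towards C8, and trifluoroacetylation followed by diazo transfer occurs there.

**Step 16**
Reactants: 21 3-diazo derivative of ketone 19
Product: 22 8-syn-(tert-butyldimethylsilyloxy)-7-methylidene-3-(triethylsilyl)bicyclo[3.2.1]octan-2-one
Conditions: Rh2(OAc)4 (1 mol %), Et3SiH (5 equiv), CH2Cl2, 23 °C, slow addition of 21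
Reagents that add atoms: triethylsilane, CC[SiH](CC)CC
Why: Rhodium carbenoid insertion into the Si–H bond gives the α-silyl ketone, with excess silane expected to outrun the 1,2-hydride shift.

**Step 17**
Reactants: 22 8-syn-(tert-butyldimethylsilyloxy)-7-methylidene-3-(triethylsilyl)bicyclo[3.2.1]octan-2-one
Product: 23 8-syn-(tert-butyldimethylsilyloxy)-7-methylidene-3-(triethylsilyl)bicyclo[3.2.1]oct-2-en-2-yl trifluoromethanesulfonate
Conditions: KN(SiMe3)2, THF, −78 °C; PhNTf2, −78 to 0 °C; then aq NH4Cl
Reagents that add atoms: N-phenylbis(trifluoromethanesulfonimide), O=S(=O)(N(c1ccccc1)S(=O)(=O)C(F)(F)F)C(F)(F)F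
Why: Enolate O-triflation: the only possible enolate (C9=C8, bearing silicon) is trapped as the vicinal silyl enol triflate, the cycloalkyne precursor.

**Step 18**
Reactants: 23 silyl enol triflate; 8 ring A diene
Product: 25 tetracyclic 5,8-diene enol acetate, via bicyclooctyne 24 (not isolated)
Conditions: CsF (4 equiv), 8 (3 equiv), MeCN, 23 °C, slow addition of 23
Reagents that add atoms: none
Why: Proposed new method: fluoride attacks the C8 triethylsilyl group and syn 1,2-loss of triflate releases bicyclo[3.2.1]oct-2-yne 24, whose bent in-plane π bond adds to the s-cis 2-acetoxydiene in a concerted, asynchronous (4+2) cycloaddition; the closest known reactions are the fluoride-triggered Diels–Alder trapping of cyclohexyne from its silyl triflate and the thermal addition of acetylenic esters to 2,6,6-trimethyl-1-vinylcyclohexene, which builds a decalin diene with the same quaternary carbon, but a bridged bicyclooctyne has not been joined to a fully substituted diene terminus. Ring B closes by intermolecular (4+2) annulation, with C7–C8 and C9–C10 formed together, C8=C9 left tetrasubstituted and C5=C6 left as the enol acetate. The one new stereocentre, C10, is controlled by the allylic C1 acetate, which should sit pseudoaxial to avoid A(1,2) strain with the C10 methyl and so block the α face; the alkyne then adds to the β face, where ring A lies under the planar C15 methylidene carbon of the two-carbon bridge and not under C12–H, so the two enantiopure partners should be matched. The step needs C7-to-C8 regiochemistry, which should follow from the unhindered, acetoxy-activated CH2 terminus bonding first to C8, the alkyne carbon that is more open and more electrophilic because the bridgehead pinches the angle at C9. Excess diene and slow release of 24 are meant to suppress oligomerisation, ene and (2+2) pathways, and the silyl ether and both acetates should tolerate CsF in acetonitrile.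

**Step 19**
Reactants: 25 tetracyclic 5,8-diene enol acetate
Product: 27 6α-hydroxy 1α-acetate, via ketone 26 (not isolated)
Conditions: NaBH4 (excess), EtOH–THF (4:1), 0 to 23 °C
Reagents that add atoms: none
Why: Borohydride reduction of an enol acetate, as in the conversion of steroidal dienol acetates into homoallylic alcohols: the enol ester is cleaved, the enolate should be protonated at C5 on the β face anti to the axial C10 methyl (trans ring fusion), and the non-conjugated ketone is reduced at once from the same face to the axial 6α alcohol before C8=C9 can move into conjugation.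

**Step 20**
Reactants: 27 6α-hydroxy 1α-acetate
Product: 28 1α,6α-diacetate
Conditions: Ac2O, DMAP, pyridine, 40 °C
Reagents that add atoms: acetic anhydride, CC(=O)OC(C)=O
Why: DMAP-catalysed acetylation of the hindered axial C6 alcohol completes the two acetates; any C1 alcohol formed by acetate loss in step 19 converges here.

**Step 21**
Reactants: 28 1α,6α-diacetate
Product: 30 15-ketone, via diol 29 (not isolated)
Conditions: OsO4 (2 mol %), NaIO4 (4 equiv), 2,6-lutidine, dioxane–H2O (3:1), 23 °C
Reagents that add atoms: osmium tetroxide, O=[Os](=O)(=O)=O; sodium periodate, [Na+].[O-]I(=O)(=O)=O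
Why: Lemieux–Johnson cleavage: OsO4 should dihydroxylate the exposed 1,1-disubstituted C15 methylidene far faster than the buried tetrasubstituted C8=C9 alkene, and periodate cleaves the diol to the C15 ketone.

**Step 22**
Reactants: 30 15-ketone
Product: 31 12-O-silyl ether of the target
Conditions: (CH2O)n, PhNHMe·CF3CO2H, THF, 65 °C
Reagents that add atoms: paraformaldehyde (formaldehyde), C=O
Why: Mannich-type α-methylenation with formaldehyde and a secondary ammonium salt: the ketone can enolise only towards C16 because C11 is a bridgehead, and the weakly acidic medium leaves the acetates and the silyl ether intact.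

**Step 23**
Reactants: 31 12-O-silyl ether of the target
Product: 32 1alpha,6alpha-diacetoxyjungermannenone C
Conditions: HF·pyridine, THF–pyridine, 0 to 23 °C
Reagents that add atoms: none
Why: Fluoride-mediated cleavage of the silyl ether under buffered acidic conditions that the enone and the acetates tolerate frees the C12 alcohol.

**Compound list**
1 | 4,4-dimethylcyclohexane-1,3-dione | CC1(C)CCC(=O)CC1=O | starting material
2 | 2,4,4-trimethylcyclohexane-1,3-dione | CC1C(=O)CCC(C)(C)C1=O | intermediate
3 | 3-isobutoxy-2,6,6-trimethylcyclohex-2-en-1-one | CC(C)COC1=C(C)C(=O)C(C)(C)CC1 | intermediate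
4 | bromomagnesium alkoxide of 1-ethynyl-3-isobutoxy-2,6,6-trimethylcyclohex-2-en-1-ol (racemic, drawn as the alcohol) | CC(C)COC1=C(C)C(O)(C#C)C(C)(C)CC1 | intermediate (not isolated)
5 | 3-ethynyl-2,4,4-trimethylcyclohex-2-en-1-one | C#CC1=C(C)C(=O)CCC1(C)C | intermediate
6 | (S)-3-ethynyl-2,4,4-trimethylcyclohex-2-en-1-ol | C#CC1=C(C)[C@@H](O)CCC1(C)C | intermediate
7 | (S)-3-ethynyl-2,4,4-trimethylcyclohex-2-en-1-yl acetate | C#CC1=C(C)[C@@H](OC(C)=O)CCC1(C)C | intermediate
8 | 1-[(3S)-3-acetoxy-2,6,6-trimethylcyclohex-1-en-1-yl]vinyl acetate (ring A diene, C7=C6(OAc)–C5=C10) | C=C(OC(C)=O)C1=C(C)[C@@H](OC(C)=O)CCC1(C)C | intermediate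
9 | pent-4-ynal | C#CCCC=O | starting material
10 | but-3-en-2-one | CC(=O)C=C | starting material
11 | (R)-5-oxo-2-(prop-2-yn-1-yl)hexanal | O=C[C@@H](CC#C)CCC(C)=O | intermediate (not isolated)
12 | (R)-4-(prop-2-yn-1-yl)cyclohex-2-en-1-one | O=C1C=C[C@@H](CC#C)CC1 | intermediate
13 | (4R)-2,3-epoxy-4-(prop-2-yn-1-yl)cyclohexan-1-one, oxirane trans to the propargyl group | O=C1[C@@H]2O[C@@H]2[C@@H](CC#C)CC1 | intermediate
14 | (3S,4R)-3-hydroxy-4-(prop-2-yn-1-yl)cyclohexan-1-one | O=C1C[C@H](O)[C@@H](CC#C)CC1 | intermediate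
15 | (R)-4-(prop-2-yn-1-yl)cyclohexane-1,3-dione | O=C1CC(=O)[C@@H](CC#C)CC1 | intermediate
16 | (R)-3-methoxy-6-(prop-2-yn-1-yl)cyclohex-2-en-1-one | COC1=CC(=O)[C@@H](CC#C)CC1 | intermediate
17 | (1S,6R)-3-methoxy-6-(prop-2-yn-1-yl)cyclohex-2-en-1-ol (hydroxyl cis to propargyl) | COC1=C[C@@H](O)[C@@H](CC#C)CC1 | intermediate
18 | tert-butyl{[(1S,6R)-3-methoxy-6-(prop-2-yn-1-yl)cyclohex-2-en-1-yl]oxy}dimethylsilane | COC1=C[C@@H](O[Si](C)(C)C(C)(C)C)[C@@H](CC#C)CC1 | intermediate
19 | 8-syn-(tert-butyldimethylsilyloxy)-7-methylidenebicyclo[3.2.1]octan-2-one (C9 ketone, C15 methylidene, C12 silyloxy syn to the C15–C16 bridge) | C1C(=C)[C@@H]2C(=O)CC[C@H]1[C@@H]2O[Si](C)(C)C(C)(C)C | intermediate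
20 | 3-(trifluoroacetyl) derivative of 19 | C1C(=C)[C@@H]2C(=O)C(C(=O)C(F)(F)F)C[C@H]1[C@@H]2O[Si](C)(C)C(C)(C)C | intermediate (not isolated)
21 | 8-syn-(tert-butyldimethylsilyloxy)-3-diazo-7-methylidenebicyclo[3.2.1]octan-2-one | C1C(=C)[C@@H]2C(=O)C(=[N+]=[N-])C[C@H]1[C@@H]2O[Si](C)(C)C(C)(C)C | intermediate
22 | 8-syn-(tert-butyldimethylsilyloxy)-7-methylidene-3-(triethylsilyl)bicyclo[3.2.1]octan-2-one (C3 epimers) | C1C(=C)[C@@H]2C(=O)C([Si](CC)(CC)CC)C[C@H]1[C@@H]2O[Si](C)(C)C(C)(C)C | intermediate
23 | 8-syn-(tert-butyldimethylsilyloxy)-7-methylidene-3-(triethylsilyl)bicyclo[3.2.1]oct-2-en-2-yl trifluoromethanesulfonate (C9 triflate, C8 silane) | C1C(=C)[C@@H]2C(OS(=O)(=O)C(F)(F)F)=C([Si](CC)(CC)CC)C[C@H]1[C@@H]2O[Si](C)(C)C(C)(C)C | intermediate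
24 | 8-syn-(tert-butyldimethylsilyloxy)-7-methylidenebicyclo[3.2.1]oct-2-yne (C8≡C9) | C1C(=C)[C@@H]2C#CC[C@H]1[C@@H]2O[Si](C)(C)C(C)(C)C | intermediate (not isolated)
25 | tetracyclic 5,8-diene: 1α-acetoxy, 6-acetoxy (enol acetate C5=C6), 10α-methyl, 12-silyloxy, 15-methylidene | C1C(=C)[C@@H]2C3=C(CC(OC(C)=O)=C4C(C)(C)CC[C@H](OC(C)=O)[C@@]34C)C[C@H]1[C@@H]2O[Si](C)(C)C(C)(C)C | intermediate
26 | 8-en-6-one: 5β-H (trans ring fusion), 1α-acetoxy, 12-silyloxy, 15-methylidene | C1C(=C)[C@@H]2C3=C(CC(=O)[C@@H]4C(C)(C)CC[C@H](OC(C)=O)[C@@]34C)C[C@H]1[C@@H]2O[Si](C)(C)C(C)(C)C | intermediate (not isolated)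
27 | 6α-hydroxy 1α-acetate: 5β-H, 8-ene, 12-silyloxy, 15-methylidene | C1C(=C)[C@@H]2C3=C(C[C@H](O)[C@@H]4C(C)(C)CC[C@H](OC(C)=O)[C@@]34C)C[C@H]1[C@@H]2O[Si](C)(C)C(C)(C)C | intermediate
28 | 1α,6α-diacetate: 8-ene, 12-silyloxy, 15-methylidene | C1C(=C)[C@@H]2C3=C(C[C@H](OC(C)=O)[C@@H]4C(C)(C)CC[C@H](OC(C)=O)[C@@]34C)C[C@H]1[C@@H]2O[Si](C)(C)C(C)(C)C | intermediate
29 | 15-hydroxy-15-(hydroxymethyl) diol of 28 (C15 configuration open) | C1C(O)(CO)[C@@H]2C3=C(C[C@H](OC(C)=O)[C@@H]4C(C)(C)CC[C@H](OC(C)=O)[C@@]34C)C[C@H]1[C@@H]2O[Si](C)(C)C(C)(C)C | intermediate (not isolated)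
30 | 15-ketone: 1α,6α-diacetoxy, 8-ene, 12-silyloxy, C16 CH2 | C1C(=O)[C@@H]2C3=C(C[C@H](OC(C)=O)[C@@H]4C(C)(C)CC[C@H](OC(C)=O)[C@@]34C)C[C@H]1[C@@H]2O[Si](C)(C)C(C)(C)C | intermediate
31 | 12-O-(tert-butyldimethylsilyl) ether of the target | C=C1C(=O)[C@@H]2C3=C(C[C@H](OC(C)=O)[C@@H]4C(C)(C)CC[C@H](OC(C)=O)[C@@]34C)C[C@H]1[C@@H]2O[Si](C)(C)C(C)(C)C | intermediate
32 | 1alpha,6alpha-diacetoxyjungermannenone C | C=C1C(=O)[C@@H]2C3=C(C[C@H](OC(C)=O)[C@@H]4C(C)(C)CC[C@H](OC(C)=O)[C@@]34C)C[C@H]1[C@@H]2O | target

**Count**
Total steps: 23. Longest linear sequence: 17 (steps 7–23).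

**Steps most likely to fail**

Step 18. The strained alkyne may be consumed by ene reaction with the allylic C–H bonds of the hindered, twisted diene, by (2+2) addition to the enol acetate or by oligomerisation. Fluoride may also cleave the enol acetate, and regiochemical or facial leakage at the quaternary centre is possible. The fallback uses only known reactions; it sets out from ketone 19 and acetate 7 and returns at ketone 26. Acetate 7 is brominated at the alkyne terminus (NBS, AgNO3, acetone) to bromoalkyne F1, and Ph3PAuNTf2-catalysed hydration gives bromomethyl ketone F2. The pyrrolidine enamine of 19, which can form only towards C8, is alkylated with F2 and hydrolysed to 1,4-diketone F3. SmI2–HMPA ketyl–olefin cyclisation joins C9 to the enone β-carbon C10 anti to the C1 acetate, and protonation of the samarium enolate at C5 gives hydroxy ketone F4. Dehydration of the tertiary C9 alcohol towards C8 with the Burgess reagent gives 26, which the borohydride of step 19 reduces to 27.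

Step 6. The alkyne sits beside a quaternary carbon and a tetrasubstituted alkene, so acetic acid addition may stall or turn anti-Markovnikov, or the allylic acetate may ionise on the metal. The fallback sets out from alcohol 6 and returns at diene 8. Ph3PAuNTf2-catalysed hydration of the alkyne in wet dioxane gives hydroxy methyl ketone F5. KN(SiMe3)2 (2.2 equiv, −78 °C) then forms the alkoxide and the kinetic methyl-ketone enolate, and acetic anhydride acetylates both oxygens to give 8.

Step 16. A 1,2-hydride shift of the rhodium carbenoid to the conjugated enone may outrun Si–H insertion. The fallback sets out from ketone 19 and returns at silyl triflate 23. Bromination of the C8 enolate (LiN(SiMe3)2, then NBS) gives bromo ketone F6, and Et3SiOTf/Et3N gives bromo enol silyl ether F7. t-BuLi at −78 °C exchanges bromine for lithium, the silyl group migrates from oxygen to C8 (retro-Brook rearrangement, as in the preparation of 2-silylaryl triflates), and PhNTf2 triflates the resulting enolate to 23.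

**Further compounds**
F1 | step 18 | (S)-3-(bromoethynyl)-2,4,4-trimethylcyclohex-2-en-1-yl acetate | BrC#CC1=C(C)[C@@H](OC(C)=O)CCC1(C)C
F2 | step 18 | (S)-3-(2-bromoacetyl)-2,4,4-trimethylcyclohex-2-en-1-yl acetate | BrCC(=O)C1=C(C)[C@@H](OC(C)=O)CCC1(C)C
F3 | step 18 | 1,4-diketone: ketone 19 carrying at C8 the CH2C(=O) group of the ring A enone (C8 epimers) | C1C(=C)[C@@H]2C(=O)C(CC(=O)C3=C(C)[C@@H](OC(C)=O)CCC3(C)C)C[C@H]1[C@@H]2O[Si](C)(C)C(C)(C)C
F4 | step 18 | tetracyclic 9-hydroxy-6-ketone: 5β-H, 10α-methyl, 1α-acetoxy, 12-silyloxy, 15-methylidene (C8 and C9 configurations open) | C1C(=C)[C@@H]2C3(O)C(CC(=O)[C@@H]4C(C)(C)CC[C@H](OC(C)=O)[C@@]34C)C[C@H]1[C@@H]2O[Si](C)(C)C(C)(C)C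
F5 | step 6 | 1-[(3S)-3-hydroxy-2,6,6-trimethylcyclohex-1-en-1-yl]ethan-1-one | CC(=O)C1=C(C)[C@@H](O)CCC1(C)C
F6 | step 16 | 3-bromo-8-syn-(tert-butyldimethylsilyloxy)-7-methylidenebicyclo[3.2.1]octan-2-one (C3 epimers) | C1C(=C)[C@@H]2C(=O)C(Br)C[C@H]1[C@@H]2O[Si](C)(C)C(C)(C)C
F7 | step 16 | 3-bromo-8-syn-(tert-butyldimethylsilyloxy)-7-methylidene-2-(triethylsilyloxy)bicyclo[3.2.1]oct-2-ene | C1C(=C)[C@@H]2C(O[Si](CC)(CC)CC)=C(Br)C[C@H]1[C@@H]2O[Si](C)(C)C(C)(C)C
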